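**Remarks on the chemistry.** The heptane chain is numbered C1–C7 from the 4-hydroxyphenyl ring (ring A, on C1) to the 3,4-dihydroxyphenyl ring (ring B, on C7), and all names below use this numbering. With it, the target 14 has a free hydroxyl on C3 and the acetate on C5, and both centres are R, which is the anti-1,3-diol arrangement. Bromide 7 is assumed to be a catalogue compound; if it has to be made, one Appel bromination of the corresponding commercial primary alcohol suffices and the route is unchanged.

## Analysis of the target

14 is an open-chain diarylheptanoid: a heptane chain C1–C7 with ring A on C1 and ring B on C7, and no ring besides the two arenes. The only stereocentres are C3, which bears the free hydroxyl O3–H, and C5, which bears the acetoxy group O5–C(=O)CH3. Both are R, so the C3–O/C5–O pair is a 1,3-anti diol, and the two halves of the chain would be related by a C2 axis if rings A and B were the same. This near-symmetry is the real difficulty: C3 and C5 have identical surroundings as far as the arenes (the first constitutional difference, the C3' oxygen of ring B, lies six bonds from C5). No acylating reagent or catalyst can therefore be expected to choose O5 over O3, and the wrong monoacetate would be almost inseparable from the right one. For the same reason, any intermediate in which C3 and C5 carry the same functional group has lost the information on which oxygen is to be acetylated. The molecule is also labile: the acetyl group can migrate from O5 to O3 through a six-membered orthoester intermediate under base or acid, the ester does not survive ester-cleaving deprotections, and the free catechol of ring B is oxidised in air under basic conditions. The feature that the route seizes is the array C3(H)–O3H / C5–O5–C(=O)CH3. An anti-1,3-diol monoester is the retron of a Tishchenko hydride shift, so the acetyl carbon and the hydrogen on C3 are read as the carbonyl carbon and the aldehydic hydrogen of one molecule of acetaldehyde (11). With that reading the target shrinks to a β-hydroxy ketone with a single stereocentre (10).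

## Retrosynthetic reasoning

**14 ⇒ 13 (three ArO–H bonds).** The three phenols are masked as benzyl ethers until the last step. Benzyl is chosen because its removal by catalytic hydrogenolysis needs neither acid, base nor nucleophile, which a 1,3-diol monoacetate and a catechol both demand. The forward step has to cleave three aryl benzyl ethers and leave the secondary acetate on O5.

**13 ⇒ 10 + 11 (C3–H and O5–C(acyl), the key disconnection).** Both bonds are cut in one transform, an Evans–Tishchenko reduction run backwards. The cut is made here because it is the only disconnection in which the position of the acetyl group and the configuration of C3 follow from the same transition state: the hydride that creates C3 comes from a hemiacetal built on O5, so the acyl group cannot end up anywhere else. What is gained is the loss of one stereocentre, the loss of the O3/O5 differentiation problem and the loss of every alcohol protecting group. The forward reaction has to deliver hydride to one face of the C3 carbonyl of 10 under control of C5 and leave the product before the acetyl group can migrate.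

**10 ⇒ 6 + 7 (C2–C3, through 8 and 9).** The ring-A arm is attached by a Weinreb ketone synthesis. The obvious cut, C4–C5 by an aldol union of a methyl ketone with an aldehyde, is avoided, because such aldol additions to unbranched aliphatic aldehydes are not reliably enantioselective. Cutting C2–C3 instead keeps C3 as an amide carbon while C5 is already a carbinol, so C3 and C5 are never both ketones in any intermediate. That difference in functional group is the information which the Tishchenko step later translates into the position of the acetate. The forward step has to stop at the ketone and must not touch C5.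

**6 ⇒ 5 (C5–H).** The C5 stereocentre is set by chelation-directed asymmetric hydrogenation of a β-keto amide with a chiral ruthenium diphosphine catalyst. This reaction class has a predictable sense and does not depend on the size of the two substituents on the ketone, which here are both unbranched chains. The forward step has to reduce the ketone only and leave the N–O bond and the benzyl ethers alone.

**5 ⇒ 2 + 3 (C4–C5, through 4).** A crossed Claisen condensation joins the ester carbon of 2 (the future C5) to the methyl carbon of the acetamide 3 (the future C4). The amide carbon of 3 becomes C3, so the two-carbon unit brings the Weinreb handle with it.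

**2 ⇒ 1 (two ArO–C bonds and one CO2–C bond).** Exhaustive benzylation of commercial dihydrocaffeic acid 1 protects the catechol and turns the carboxylic acid into an acylating ester in the same operation.

## Alternatives that were turned down

**Alternative 1: (the textbook route) make the diol first, acetylate afterwards.** The disconnection is C4–C5 by Claisen condensation to the 1,3-diketone A1, followed by the C3–H and C5–H bonds together. The forward key step is a double asymmetric hydrogenation of A1 to the (3R,5R)-diol A2, which sets both stereocentres as a group, followed by monoacetylation. It was turned down because A2 is pseudo-C2-symmetric. O3–H and O5–H differ only by a benzyloxy group six bonds away, so monoacetylation must give 13 and its regioisomer A3 in about equal amounts besides over-acetylation. The orthoester trick for monoacylation opens in both directions for the same reason, and a lipase meets two R-configured carbinols with the same local environment. The repair is to introduce the two alcohols one at a time with two orthogonal protecting groups; this costs at least four extra steps and throws away the advantage of the double hydrogenation.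

**Alternative 2: one-pot three-component aldol–Tishchenko coupling.** The disconnection is C4–C5, C3–H and O5–C(acyl) in a single operation. In the forward key step the lithium enolate of ketone A4 adds to aldehyde A5, and the lithium aldolate is intercepted by 11 and undergoes the hydride shift to the anti monoacetate A6. This is the most convergent reading of the target, but A6 is racemic, because none of the three components is chiral, and a resolution would cost half of the material. The step is also mechanistically fragile. Lithium aldolates revert to enolate and aldehyde at the temperature at which the hydride shift proceeds, so the enolate of A4 would be handed over to the excess of the more electrophilic 11. A5 also competes with 11 as hydride donor, which would put the wrong acyl group on O5. Catalytic enantioselective versions of this cascade exist only where acceptor and hydride donor are the same aldehyde, which cannot give an acetate on this skeleton.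

**Alternative 3: two-directional opening of a C2-symmetric diepoxide.** The disconnection is C1–C2 and C6–C7. In the forward key step the diepoxide A7, which carries both stereocentres, is opened at its termini by two different benzylic copper reagents, first the ring-B nucleophile to give epoxy alcohol A8, then the ring-A nucleophile. It was turned down for three reasons. The two epoxides of A7 are homotopic and react independently, so the first opening is statistical. The acetyl group cannot be placed on O5 of A8 before the second opening, because the organometallic reagent attacks esters and the C3 alkoxide formed in that opening sits 1,3 to the acetate, the exact arrangement for acyl migration. O5 therefore needs a temporary group and O3 a second one, and the route ends in the same protect–swap–deprotect sequence as alternative 1. In addition, 4-alkoxybenzyl organometallics are prone to homocoupling, and A7 is itself several steps from commercial material.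

Key step: step 5

## Route

Step 1
Reactants: 1 3-(3,4-dihydroxyphenyl)propanoic acid (dihydrocaffeic acid)
Product: 2 benzyl 3-[3,4-bis(benzyloxy)phenyl]propanoate
Conditions: BnBr (3.5 equiv), K2CO3 (4 equiv), KI (cat.), DMF, 60 °C, Ar
Reagents that add atoms: benzyl bromide, BrCc1ccccc1
Why: Williamson O-alkylation of both phenoxides and SN2 esterification of the carboxylate in one operation; argon keeps the catecholate from air oxidation. The benzyl ester is the acylating group for step 2, so no separate activation is needed.

Step 2
Reactants: 2 benzyl 3-[3,4-bis(benzyloxy)phenyl]propanoate; 3 N-methoxy-N-methylacetamide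
Product: 5 5-[3,4-bis(benzyloxy)phenyl]-N-methoxy-N-methyl-3-oxopentanamide, via lithium amide enolate 4 (not isolated)
Conditions: 3 (2.5 equiv), LDA (2.5 equiv), THF, -78 °C; then 2, -78 to -40 °C; aq. NH4Cl
Reagents that add atoms: none
Why: Crossed Claisen condensation: the preformed enolate 4 is acylated by the benzyl ester with loss of benzyloxide. The second equivalent of 4 deprotonates the β-keto amide as it forms, which makes the acylation irreversible and shields the new ketone from a second attack.

Step 3
Reactants: 5 5-[3,4-bis(benzyloxy)phenyl]-N-methoxy-N-methyl-3-oxopentanamide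
Product: 6 (3R)-5-[3,4-bis(benzyloxy)phenyl]-3-hydroxy-N-methoxy-N-methylpentanamide
Conditions: [RuCl((R)-BINAP)(p-cymene)]Cl (1 mol%), H2 (30 bar), EtOH, 60 °C
Reagents that add atoms: none
Why: Noyori asymmetric hydrogenation of a β-keto amide: ketone and amide carbonyl chelate ruthenium, and the (R)-BINAP ligand should deliver hydride to the face that gives the 3R carbinol, the same sense as for (R)-3-hydroxybutanoates from 3-oxobutanoates. Homogeneous ruthenium should leave the aryl benzyl ethers and the N–O bond intact.

Step 4
Reactants: 6 (3R)-5-[3,4-bis(benzyloxy)phenyl]-3-hydroxy-N-methoxy-N-methylpentanamide; 7 1-(benzyloxy)-4-(2-bromoethyl)benzene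
Product: 10 (5R)-7-[3,4-bis(benzyloxy)phenyl]-1-[4-(benzyloxy)phenyl]-5-hydroxyheptan-3-one, via Grignard reagent 8 (not isolated), via magnesium hemiaminal chelate 9 (not isolated)
Conditions: 7 (3.2 equiv), Mg, THF, 40 °C; then 6, THF, -10 to 20 °C; aq. NH4Cl, 0 °C
Reagents that add atoms: none
Why: Weinreb ketone synthesis on the unprotected β-hydroxy amide: the first equivalent of 8 forms the magnesium alkoxide, and further reagent adds once to the amide. The N-methoxy chelate 9 persists until the quench, so no tertiary alcohol can form. The carbinol carbon is not involved and keeps its configuration (it is C5 of the heptane chain from here on).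

Step 5
Reactants: 10 (5R)-7-[3,4-bis(benzyloxy)phenyl]-1-[4-(benzyloxy)phenyl]-5-hydroxyheptan-3-one; 11 acetaldehyde
Product: 13 (3R,5R)-7-[3,4-bis(benzyloxy)phenyl]-1-[4-(benzyloxy)phenyl]-3-hydroxyheptan-5-yl acetate, via samarium hemiacetal 12 (not isolated)
Conditions: 11 (8 equiv, freshly distilled), SmI2 (0.2 equiv, 0.1 M in THF), THF, -10 °C, dark; cold aq. NaHCO3
Reagents that add atoms: none
Why: Samarium-catalysed Evans–Tishchenko reduction, whose closest precedent is the reduction of acyclic β-hydroxy ketones with acetaldehyde and substoichiometric SmI2. SmI2 is oxidised by 11 to a Sm(III) alkoxide, which exchanges onto O5 of 10; the O5 alkoxide adds to a further molecule of 11 to give the hemiacetal 12, in which samarium bridges the hemiacetal oxygen and the C3 carbonyl oxygen. Within this chelate the hemiacetal C–H is transferred as hydride to C3 through a chair-like six-membered transition state, and the hemiacetal carbon emerges as the acetyl carbonyl on O5 while O3 becomes the samarium alkoxide that carries the catalytic cycle. No ring of the product is closed; the only ring is the transient chelate. The new stereocentre C3 is controlled by C5: with the C6 chain and the C2 chain equatorial on the chelate, hydride can reach only the carbonyl face that gives the 1,3-anti relationship, that is 3R from 5R. The constitutional selectivity (acetyl on O5, never on O3) is secured by the mechanism, since the acyl carbon is bound to O5 before the hydride moves; it is preserved by the low temperature, a short reaction time and the cold bicarbonate quench, which keep the O3 alkoxide from attacking the new ester. Chemoselectivity over aldol reactions of 11 and retro-aldol cleavage of 10 rests on the weak basicity of Sm(III) alkoxides at -10 °C; the aryl benzyl ethers are inert.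

Step 6
Reactants: 13 (3R,5R)-7-[3,4-bis(benzyloxy)phenyl]-1-[4-(benzyloxy)phenyl]-3-hydroxyheptan-5-yl acetate
Product: 14 (3R,5R)-7-(3,4-dihydroxyphenyl)-3-hydroxy-1-(4-hydroxyphenyl)heptan-5-yl acetate (target)
Conditions: H2 (1 atm), 10% Pd/C, EtOAc, 20 °C; filtration under Ar
Reagents that add atoms: none
Why: Hydrogenolysis of the three aryl benzyl ethers; the C3–O and C5–O bonds are not benzylic and are not cleaved. The medium is neutral and aprotic, so neither 1,3-acyl migration nor transesterification of the acetate is expected, and the catechol is kept under inert gas after filtration.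

## Compound list

1 | 3-(3,4-dihydroxyphenyl)propanoic acid | OC(=O)CCc1ccc(O)c(O)c1 | starting material
2 | benzyl 3-[3,4-bis(benzyloxy)phenyl]propanoate | O=C(CCc1ccc(OCc2ccccc2)c(OCc2ccccc2)c1)OCc1ccccc1 | intermediate
3 | N-methoxy-N-methylacetamide | CC(=O)N(C)OC | starting material
4 | lithium enolate of N-methoxy-N-methylacetamide | C=C(O[Li])N(C)OC | intermediate
5 | 5-[3,4-bis(benzyloxy)phenyl]-N-methoxy-N-methyl-3-oxopentanamide | CON(C)C(=O)CC(=O)CCc1ccc(OCc2ccccc2)c(OCc2ccccc2)c1 | intermediate
6 | (3R)-5-[3,4-bis(benzyloxy)phenyl]-3-hydroxy-N-methoxy-N-methylpentanamide | CON(C)C(=O)C[C@H](O)CCc1ccc(OCc2ccccc2)c(OCc2ccccc2)c1 | intermediate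
7 | 1-(benzyloxy)-4-(2-bromoethyl)benzene | BrCCc1ccc(OCc2ccccc2)cc1 | starting material
8 | 2-[4-(benzyloxy)phenyl]ethylmagnesium bromide | Br[Mg]CCc1ccc(OCc2ccccc2)cc1 | intermediate
9 | bis(bromomagnesium) alkoxide of the tetrahedral adduct of 8 and 6 (N-methoxy hemiaminal chelate, 5R) | CON(C)C(CCc1ccc(OCc2ccccc2)cc1)(O[Mg]Br)C[C@H](O[Mg]Br)CCc1ccc(OCc2ccccc2)c(OCc2ccccc2)c1 | intermediate
10 | (5R)-7-[3,4-bis(benzyloxy)phenyl]-1-[4-(benzyloxy)phenyl]-5-hydroxyheptan-3-one | O=C(CCc1ccc(OCc2ccccc2)cc1)C[C@H](O)CCc1ccc(OCc2ccccc2)c(OCc2ccccc2)c1 | intermediate
11 | acetaldehyde | CC=O | starting material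
12 | samarium(III) alkoxide of the O5 hemiacetal of 10 and 11 (5R) | CC(O[Sm](I)I)O[C@H](CCc1ccc(OCc2ccccc2)c(OCc2ccccc2)c1)CC(=O)CCc1ccc(OCc2ccccc2)cc1 | intermediate
13 | (3R,5R)-7-[3,4-bis(benzyloxy)phenyl]-1-[4-(benzyloxy)phenyl]-3-hydroxyheptan-5-yl acetate | CC(=O)O[C@H](CCc1ccc(OCc2ccccc2)c(OCc2ccccc2)c1)C[C@H](O)CCc1ccc(OCc2ccccc2)cc1 | intermediate
14 | (3R,5R)-7-(3,4-dihydroxyphenyl)-3-hydroxy-1-(4-hydroxyphenyl)heptan-5-yl acetate | CC(=O)O[C@H](CCc1ccc(O)c(O)c1)C[C@H](O)CCc1ccc(O)cc1 | target

## Step count and risk

Total step count: 6. Longest linear sequence: 6 steps (1 → 2 → 5 → 6 → 10 → 13 → 14); 3, 7 and 11 enter as bought building blocks.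

**Step 5 (key step).** The most likely failure is 1,3-acyl migration from O5 to O3 in the samarium alkoxide of the product, through a six-membered orthoester-type intermediate, if turnover is slow or the quench is delayed. Because C3 and C5 are almost equivalent, the migrated isomer could not be removed, so constitutional purity would be lost. A second risk is consumption of 11 by self-condensation, which stalls the cycle. The fallback replaces the substrate-directed hydride shift by catalyst-controlled reduction after the acetate is in place. It sets out from 6: three equivalents of the lithium acetylide of commercial 1-(benzyloxy)-4-ethynylbenzene (n-BuLi, THF, -78 to 0 °C) should give (5R)-7-[3,4-bis(benzyloxy)phenyl]-1-[4-(benzyloxy)phenyl]-5-hydroxyhept-1-yn-3-one F1. Acetylation of O5 (Ac2O, pyridine, 0 °C) gives (5R)-7-[3,4-bis(benzyloxy)phenyl]-1-[4-(benzyloxy)phenyl]-3-oxohept-1-yn-5-yl acetate F2. Asymmetric transfer hydrogenation with RuCl[(S,S)-TsDPEN](p-cymene) in HCO2H/Et3N should reduce the ynone under catalyst control to (3S,5R)-7-[3,4-bis(benzyloxy)phenyl]-1-[4-(benzyloxy)phenyl]-3-hydroxyhept-1-yn-5-yl acetate F3. The descriptor 3S in the alkyne series is the same spatial arrangement as 3R in 14, because the alkynyl carbon outranks C4. Hydrogenation over Pd/C in EtOAc then saturates the alkyne and removes the three benzyl groups in one operation, so this path comes back to the route at 14. In it the acetyl group is on O5 before O3 exists as a hydroxyl, and it never meets a basic alkoxide afterwards.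

**Step 3.** The N-methoxy amide is a more hindered and weaker chelating partner for ruthenium than an ester, so incomplete conversion or lower facial discrimination is the most likely failure; forcing conditions could start to cleave the N–O bond. The fallback uses an ester as the directing group and sets out from 2. Claisen condensation with the lithium enolate of methyl acetate (THF, -78 °C) should give methyl 5-[3,4-bis(benzyloxy)phenyl]-3-oxopentanoate F4. Hydrogenation with the same (R)-BINAP–ruthenium catalyst in MeOH, on the substrate class for which this catalysis is best established, gives methyl (3R)-5-[3,4-bis(benzyloxy)phenyl]-3-hydroxypentanoate F5. Aminolysis with N,O-dimethylhydroxylamine hydrochloride and i-PrMgCl (THF, -20 °C) converts F5 into 6, where the route is rejoined.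

**Step 2.** Proton transfer can outrun acylation: the product quenches 4 as it forms and regenerates neutral 3, which is itself an acylating agent for 4, so self-condensation of the acetamide and stalled conversion are the likely failures. The fallback builds the β-keto amide without an amide enolate and sets out from 2. Saponification (LiOH, THF/H2O) gives 3-[3,4-bis(benzyloxy)phenyl]propanoic acid F6. Activation with carbonyldiimidazole and C-acylation of Meldrum's acid gives 5-{3-[3,4-bis(benzyloxy)phenyl]propanoyl}-2,2-dimethyl-1,3-dioxane-4,6-dione F7. Heating F7 with N,O-dimethylhydroxylamine in toluene opens the dioxanedione with loss of acetone and carbon dioxide and gives 5, where the route is rejoined.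

**Step 4.** The magnesium alkoxide formed by the first equivalent of 8 can slow the addition to the amide, so that deprotonation at the CH2 between the alkoxide and the amide, or β-elimination from the dianionic stage, competes. The fallback adds the Grignard reagent to a protected substrate and sets out from 6. Silylation (TESCl, imidazole, CH2Cl2) gives (3R)-5-[3,4-bis(benzyloxy)phenyl]-N-methoxy-N-methyl-3-[(triethylsilyl)oxy]pentanamide F8. Reagent 8 (1.5 equiv) then adds to a substrate without an acidic proton and gives (5R)-7-[3,4-bis(benzyloxy)phenyl]-1-[4-(benzyloxy)phenyl]-5-[(triethylsilyl)oxy]heptan-3-one F9. AcOH/THF/H2O at 20 °C removes the silyl group and delivers 10, where the route is rejoined.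

## Further compounds

F1 | step 5 | (5R)-7-[3,4-bis(benzyloxy)phenyl]-1-[4-(benzyloxy)phenyl]-5-hydroxyhept-1-yn-3-one | O[C@H](CCc1ccc(OCc2ccccc2)c(OCc2ccccc2)c1)CC(=O)C#Cc1ccc(OCc2ccccc2)cc1
F2 | step 5 | (5R)-7-[3,4-bis(benzyloxy)phenyl]-1-[4-(benzyloxy)phenyl]-3-oxohept-1-yn-5-yl acetate | CC(=O)O[C@H](CCc1ccc(OCc2ccccc2)c(OCc2ccccc2)c1)CC(=O)C#Cc1ccc(OCc2ccccc2)cc1
F3 | step 5 | (3S,5R)-7-[3,4-bis(benzyloxy)phenyl]-1-[4-(benzyloxy)phenyl]-3-hydroxyhept-1-yn-5-yl acetate | CC(=O)O[C@H](CCc1ccc(OCc2ccccc2)c(OCc2ccccc2)c1)C[C@H](O)C#Cc1ccc(OCc2ccccc2)cc1
F4 | step 3 | methyl 5-[3,4-bis(benzyloxy)phenyl]-3-oxopentanoate | COC(=O)CC(=O)CCc1ccc(OCc2ccccc2)c(OCc2ccccc2)c1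
F5 | step 3 | methyl (3R)-5-[3,4-bis(benzyloxy)phenyl]-3-hydroxypentanoate | COC(=O)C[C@H](O)CCc1ccc(OCc2ccccc2)c(OCc2ccccc2)c1
F6 | step 2 | 3-[3,4-bis(benzyloxy)phenyl]propanoic acid | OC(=O)CCc1ccc(OCc2ccccc2)c(OCc2ccccc2)c1
F7 | step 2 | 5-{3-[3,4-bis(benzyloxy)phenyl]propanoyl}-2,2-dimethyl-1,3-dioxane-4,6-dione | CC1(C)OC(=O)C(C(=O)CCc2ccc(OCc3ccccc3)c(OCc3ccccc3)c2)C(=O)O1
F8 | step 4 | (3R)-5-[3,4-bis(benzyloxy)phenyl]-N-methoxy-N-methyl-3-[(triethylsilyl)oxy]pentanamide | CC[Si](CC)(CC)O[C@H](CCc1ccc(OCc2ccccc2)c(OCc2ccccc2)c1)CC(=O)N(C)OC
F9 | step 4 | (5R)-7-[3,4-bis(benzyloxy)phenyl]-1-[4-(benzyloxy)phenyl]-5-[(triethylsilyl)oxy]heptan-3-one | CC[Si](CC)(CC)O[C@H](CCc1ccc(OCc2ccccc2)c(OCc2ccccc2)c1)CC(=O)CCc1ccc(OCc2ccccc2)cc1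
A1 | alternative 1 | 7-[3,4-bis(benzyloxy)phenyl]-1-[4-(benzyloxy)phenyl]heptane-3,5-dione | O=C(CCc1ccc(OCc2ccccc2)cc1)CC(=O)CCc1ccc(OCc2ccccc2)c(OCc2ccccc2)c1
A2 | alternative 1 | (3R,5R)-7-[3,4-bis(benzyloxy)phenyl]-1-[4-(benzyloxy)phenyl]heptane-3,5-diol | O[C@H](CCc1ccc(OCc2ccccc2)c(OCc2ccccc2)c1)C[C@H](O)CCc1ccc(OCc2ccccc2)cc1
A3 | alternative 1 | (3R,5R)-7-[3,4-bis(benzyloxy)phenyl]-1-[4-(benzyloxy)phenyl]-5-hydroxyheptan-3-yl acetate | O[C@H](CCc1ccc(OCc2ccccc2)c(OCc2ccccc2)c1)C[C@H](OC(C)=O)CCc1ccc(OCc2ccccc2)cc1
A4 | alternative 2 | 4-[4-(benzyloxy)phenyl]butan-2-one | CC(=O)CCc1ccc(OCc2ccccc2)cc1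
A5 | alternative 2 | 3-[3,4-bis(benzyloxy)phenyl]propanal | O=CCCc1ccc(OCc2ccccc2)c(OCc2ccccc2)c1
A6 | alternative 2 | rac-(3R*,5R*)-7-[3,4-bis(benzyloxy)phenyl]-1-[4-(benzyloxy)phenyl]-3-hydroxyheptan-5-yl acetate (both enantiomers) | CC(=O)O[C@H](CCc1ccc(OCc2ccccc2)c(OCc2ccccc2)c1)C[C@H](O)CCc1ccc(OCc2ccccc2)cc1.CC(=O)O[C@@H](CCc1ccc(OCc2ccccc2)c(OCc2ccccc2)c1)C[C@@H](O)CCc1ccc(OCc2ccccc2)cc1
A7 | alternative 3 | (2S,4S)-1,2:4,5-diepoxypentane | C1O[C@H]1C[C@H]1CO1
A8 | alternative 3 | (2R)-4-[3,4-bis(benzyloxy)phenyl]-1-[(2S)-oxiran-2-yl]butan-2-ol | O[C@H](CCc1ccc(OCc2ccccc2)c(OCc2ccccc2)c1)C[C@H]1CO1
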